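All runs were generated by integration on assumed constants, noise included.

Two constants can be read from the beta run, whose readings of intermediate A are falling from the first time on.

- beta: substrate 1.4 M; coupling partner 1.1 M; run made earlier
- flask: substrate 1.4 M; coupling partner 2.10 M; time 1.0 h

beta run (percent of the substrate charged)

| time / min | intermediate A / % | target / % |
|---|---|---|
| 1.00 | 48.1 | 3.0 |
| 2.00 | 41.5 | 5.8 |
| 5.00 | 25.0 | 9.7 |
| 12.0 | 12.7 | 9.8 |

(standard deviation of a reading: 0.3 percentage points)

- the analysis behind the earlier runs scatters by 0.3 percentage points, standard deviation

* time, not beyond 1.0 h, at which the flask holds most intermediate A, in min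
* the amount of intermediate A, in percent of the substrate charged, at that time

Between the first two readings, intermediate A decays with a rate constant λ = 0.148 min⁻¹. Carried back to zero time, the first reading gives f = 55.7 %, the delivered share: the part of the substrate that enters intermediate A, ignoring decay during filling.

For my upper bound, I let partner play no part in the missing share, so the flask peaks as beta does, near 48.1 %. For my lower bound, I let substrate enter intermediate A without partner and lose the missing share by a path proportional to partner concentration c. With c held at its charge (pseudo-first-order), the two rates integrate to odds against intermediate A of ρc, where ρ = 0.722 L mol⁻¹. The flask's share is then 39.8 %, and beta's decay factor of 0.862 brings its peak to 34.3 %. I commit to that bracket, with the peak before 1.00 min.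

The forecast reads differently, that “substrate is consumed much faster”. It gives 68 %, range 60 % to 75 %, at 0.6 min, and that range lies above my bracket.

The flask gives 42.0 % at 0.855 min, inside my bracket and below the forecast's range.

    coupling partner + target → over-reaction product (k = 0.00374 L mol⁻¹ s⁻¹)
    substrate ⇌ intermediate A (K = 16.7, k = 0.0294 s⁻¹)
    substrate + coupling partner → side product (k = 0.00805 L mol⁻¹ s⁻¹)
    substrate ⇌ dormant form (K = 1.58, k = 0.0105 s⁻¹)
    intermediate A ⇌ intermediate B (K = 2.80, k = 0.00316 s⁻¹)
    intermediate A → target (k = 0.00138 s⁻¹)

The neighbouring flask is the same flask charged with 0.84 M of coupling partner, less than beta. The same odds give it a share of 62.3 %, and beta's decay factor turns that into 53.7 %. This end now lies above the beta reading, so the bracket for the neighbouring flask runs from 48.1 % up to it. Inside that bracket, the neighbouring flask reaches 49.4 %.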